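**Retrosynthetic overview**
- Feature: the quinone ring (C1=O, C2 bearing the side chain, C3–H, C4=O, C4a, C8a) is a 1,2-diacylbenzene whose acyl carbons C1 and C4 are bridged by C2=C3, a two-carbon unit equivalent to a terminal alkyne that already carries the C1' stereocentre.
- Key disconnection: C1–C2 and C3–C4, leading to 3,6-dimethoxybenzocyclobutene-1,2-dione 7 and the (S)-propargylic silyl ether 16, joined by cobalt insertion into the strained acyl–acyl bond and alkyne annulation.
- Dione 7: aryne [2+2] of 2-bromo-1,4-dimethoxybenzene with 1,1-dimethoxyethene, then benzylic dibromination and hydrolysis. Alkyne 16: Weinreb ynone synthesis, then asymmetric transfer hydrogenation, which sets C1' as (S).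
- End game: desilylation, isobutyrylation, then oxidative demethylation to the diquinone and reduction to the naphthazarin.
- Ring order: benzene ring (purchased), sacrificial four-membered ring (step 1), quinone ring (step 9).

Key step: step 9

Remark on the chemistry: the target is a naphthazarin whose two ring tautomers (side chain on the quinone ring or on the dihydroxybenzene ring) interconvert rapidly and are one compound; it is drawn as in the given SMILES.

**Route**

Step 1
Reactants: 1 2-bromo-1,4-dimethoxybenzene; 2 1,1-dimethoxyethene
Product: 5 3,6-dimethoxybenzocyclobutenone, via 3,6-dimethoxybenzyne 3 (not isolated), via benzocyclobutenone dimethyl acetal 4 (not isolated)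
Conditions: NaNH2, THF, reflux; then 1 M HCl, THF, rt
Reagents that add atoms: water, O
Why: NaNH2 removes the ring hydrogen flanked by Br and OMe and bromide is lost to give the symmetric aryne 3, whose stepwise [2+2] cycloaddition with the electron-rich ketene acetal can give only one regioisomer (4), and dilute acid then hydrolyses the acetal (aryne [2+2] cycloaddition, acetal hydrolysis).

Step 2
Reactants: 5 3,6-dimethoxybenzocyclobutenone
Product: 6 2,2-dibromo-3,6-dimethoxybenzocyclobutenone
Conditions: NBS (2.2 equiv), (PhCO2)2 (cat.), CCl4, reflux
Reagents that add atoms: N-bromosuccinimide, O=C1CCC(=O)N1Br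
Why: Wohl–Ziegler radical bromination should replace both hydrogens of the only benzylic CH2 (also alpha to the ketone), and the radical conditions in a non-polar solvent disfavour electrophilic bromination of the dimethoxyarene ring.

Step 3
Reactants: 6 2,2-dibromo-3,6-dimethoxybenzocyclobutenone
Product: 7 3,6-dimethoxybenzocyclobutene-1,2-dione
Conditions: 50% aq. H2SO4, 60 °C
Reagents that add atoms: water, O
Why: Acid-promoted hydrolysis of the benzylic gem-dibromide (ionisation assisted by the ortho-methoxy aryl ring, capture by water, loss of HBr) should give the strained but isolable 1,2-dione.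

Step 4
Reactants: 8 4-methylpent-3-enoic acid
Product: 10 N-methoxy-N,4-dimethylpent-3-enamide, via acyl imidazolide 9 (not isolated)
Conditions: 1,1'-carbonyldiimidazole, CH2Cl2, 0 °C → rt; then MeNHOMe·HCl, rt
Reagents that add atoms: N,O-dimethylhydroxylamine hydrochloride, CNOC.Cl; 1,1'-carbonyldiimidazole, O=C(n1ccnc1)n1ccnc1 (supplies the imidazole of 9 only)
Why: Amide coupling through the acyl imidazolide proceeds under near-neutral conditions, so the skipped alkene should not migrate into conjugation.

Step 5
Reactants: 10 N-methoxy-N,4-dimethylpent-3-enamide; 11 trimethylsilylacetylene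
Product: 13 6-methyl-1-(trimethylsilyl)hept-5-en-1-yn-3-one, via lithium trimethylsilylacetylide 12 (not isolated)
Conditions: 11, n-BuLi, THF, −78 °C; then 10, −78 → 0 °C; inverse quench into cold 1 M HCl
Reagents that add atoms: n-butyllithium, [Li]CCCC (supplies the lithium of 12 only)
Why: Weinreb ketone synthesis: the chelated tetrahedral adduct resists over-addition and releases the ynone only on the cold acidic quench, which also protonates the liberated hydroxylamine so that it does not add to the ynone.

Step 6
Reactants: 13 6-methyl-1-(trimethylsilyl)hept-5-en-1-yn-3-one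
Product: 14 (S)-6-methyl-1-(trimethylsilyl)hept-5-en-1-yn-3-ol
Conditions: Ru[(S,S)-TsDPEN](p-cymene) (1 mol %), i-PrOH, rt
Reagents that add atoms: none
Why: Noyori–Ikariya asymmetric transfer hydrogenation delivers hydride and proton through an outer-sphere six-membered transition state in which the alkynyl group takes the place of the aryl group of aryl ketones, so the (S,S)-catalyst should set the carbinol centre as (S), and the base-free conditions reduce the ynone carbonyl without touching or shifting the alkene.

Step 7
Reactants: 14 (S)-6-methyl-1-(trimethylsilyl)hept-5-en-1-yn-3-ol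
Product: 15 (S)-tert-butyldimethyl{[6-methyl-1-(trimethylsilyl)hept-5-en-1-yn-3-yl]oxy}silane
Conditions: TBSCl, imidazole, DMF, rt
Reagents that add atoms: tert-butyldimethylsilyl chloride, CC(C)(C)[Si](C)(C)Cl
Why: Imidazole-promoted O-silylation of the secondary alcohol (silyl ether protection) leaves the C–O bond and hence the (S)-centre untouched.

Step 8
Reactants: 15 (S)-tert-butyldimethyl{[6-methyl-1-(trimethylsilyl)hept-5-en-1-yn-3-yl]oxy}silane
Product: 16 (S)-tert-butyldimethyl[(6-methylhept-5-en-1-yn-3-yl)oxy]silane
Conditions: K2CO3, MeOH, rt
Reagents that add atoms: none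
Why: Base-catalysed protodesilylation of the alkynylsilane (methoxide attack at silicon with an acetylide leaving group) is selective because the hindered O-silyl ether has no comparable leaving group.

Step 9
Reactants: 7 3,6-dimethoxybenzocyclobutene-1,2-dione; 16 (S)-tert-butyldimethyl[(6-methylhept-5-en-1-yn-3-yl)oxy]silane
Product: 18 (S)-2-[1-(tert-butyldimethylsilyloxy)-4-methylpent-3-en-1-yl]-5,8-dimethoxy-1,4-naphthoquinone, via phthaloylcobalt metallacycle 17 (not isolated)
Conditions: ClCo(PPh3)3, PhCl, rt → 50 °C; evaporate; then 16, AgBF4 (excess), MeCN, 80–100 °C (sealed tube)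
Reagents that add atoms: chlorotris(triphenylphosphine)cobalt, Cl[Co-3]([P+](c1ccccc1)(c1ccccc1)c1ccccc1)([P+](c1ccccc1)(c1ccccc1)c1ccccc1)[P+](c1ccccc1)(c1ccccc1)c1ccccc1 (its Co, Cl and two PPh3 are held in 17 only; no reagent atom stays in 18)
Why: Monovalent cobalt adds oxidatively to the strained acyl–acyl bond of 7 to give the five-membered trivalent cobalt diacyl metallacycle 17, the release of four-membered-ring strain driving the insertion. AgBF4 then removes chloride as AgCl, the alkyne of 16 coordinates to the cationic centre and inserts into one Co–acyl bond, and C(acyl)–C(vinyl) reductive elimination from the resulting seven-membered cobaltacycle forms the second bond, so that quinone C1–C2 and C3–C4 are made and monovalent cobalt is expelled. The closest known reaction type is the stoichiometric phthaloylcobalt–alkyne naphthoquinone synthesis, used here on a new pairing of dione and alkyne. The six-membered quinone ring is closed by a metal-mediated formal [4+2] annulation (migratory insertion, then reductive elimination) directly at the quinone oxidation level, so no separate oxidation is needed. No stereocentre is created, and the propargylic C–O centre of 16 is a spectator because the medium is non-basic and the silyl ether does not ionise. Regiochemistry is no issue since 7 is symmetric and both insertion senses give 18, and the alkyne should react in preference to the trisubstituted alkene because alkynes bind cationic cobalt far more strongly and insert far faster than alkenes.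

Step 10
Reactants: 18 (S)-2-[1-(tert-butyldimethylsilyloxy)-4-methylpent-3-en-1-yl]-5,8-dimethoxy-1,4-naphthoquinone
Product: 19 (S)-2-(1-hydroxy-4-methylpent-3-en-1-yl)-5,8-dimethoxy-1,4-naphthoquinone
Conditions: HF·pyridine, pyridine, THF, 0 °C → rt
Reagents that add atoms: none
Why: Fluoride-mediated silyl ether cleavage, driven by the Si–F bond, runs under buffered conditions that should neither degrade the quinone by base nor promote acid-catalysed cyclisation of the hydroxyl onto the trisubstituted alkene, and the C–O bond is not broken, so C1' stays (S).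

Step 11
Reactants: 19 (S)-2-(1-hydroxy-4-methylpent-3-en-1-yl)-5,8-dimethoxy-1,4-naphthoquinone
Product: 20 (S)-1-(5,8-dimethoxy-1,4-dioxo-1,4-dihydronaphthalen-2-yl)-4-methylpent-3-en-1-yl 2-methylpropanoate
Conditions: (i-PrCO)2O, pyridine, DMAP (cat.), CH2Cl2, 0 °C → rt
Reagents that add atoms: isobutyric anhydride, CC(C)C(=O)OC(=O)C(C)C
Why: DMAP-catalysed acyl transfer (Steglich-type acylation) meets only one hydroxyl because both phenols are still methyl ethers, and it proceeds with retention since the C1'–O bond is not broken.

Step 12
Reactants: 20 (S)-1-(5,8-dimethoxy-1,4-dioxo-1,4-dihydronaphthalen-2-yl)-4-methylpent-3-en-1-yl 2-methylpropanoate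
Product: 22 isobutyryl alkannin, via naphthalene-1,4,5,8-tetrone 21 (not isolated)
Conditions: AgO, 6 M HNO3, acetone, 0 °C → rt (minutes); then aq. Na2S2O4, 0 °C (brief)
Reagents that add atoms: water, O
Why: Divalent silver in nitric acid oxidises the p-dimethoxybenzene ring by electron transfer, water attacks the ipso carbons and methanol is lost to give diquinone 21 (oxidative demethylation), which dithionite should reduce by two electrons to the naphthazarin while the ester, the alkene and the C1' configuration remain spectators under brief cold conditions.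

**Compound list**
1 | 2-bromo-1,4-dimethoxybenzene | COc1ccc(OC)c(Br)c1 | starting material
2 | 1,1-dimethoxyethene | C=C(OC)OC | starting material
3 | 3,6-dimethoxybenzyne (1,4-dimethoxycyclohexa-1,3-dien-5-yne) | COC1=CC=C(OC)C#C1 | intermediate
4 | 2,5,7,7-tetramethoxybicyclo[4.2.0]octa-1,3,5-triene (benzocyclobutenone dimethyl acetal) | COc1ccc(OC)c2c1CC2(OC)OC | intermediate
5 | 2,5-dimethoxybicyclo[4.2.0]octa-1,3,5-trien-7-one (3,6-dimethoxybenzocyclobutenone) | COc1ccc(OC)c2c1CC2=O | intermediate
6 | 8,8-dibromo-2,5-dimethoxybicyclo[4.2.0]octa-1,3,5-trien-7-one (2,2-dibromo-3,6-dimethoxybenzocyclobutenone) | COc1ccc(OC)c2c1C(Br)(Br)C2=O | intermediate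
7 | 2,5-dimethoxybicyclo[4.2.0]octa-1,3,5-triene-7,8-dione (3,6-dimethoxybenzocyclobutene-1,2-dione) | COc1ccc(OC)c2c1C(=O)C2=O | intermediate
8 | 4-methylpent-3-enoic acid | CC(C)=CCC(O)=O | starting material
9 | 1-(1H-imidazol-1-yl)-4-methylpent-3-en-1-one (acyl imidazolide) | CC(C)=CCC(=O)n1ccnc1 | intermediate
10 | N-methoxy-N,4-dimethylpent-3-enamide | CC(C)=CCC(=O)N(C)OC | intermediate
11 | trimethylsilylacetylene | C#C[Si](C)(C)C | starting material
12 | lithium (trimethylsilyl)acetylide | [Li]C#C[Si](C)(C)C | intermediate
13 | 6-methyl-1-(trimethylsilyl)hept-5-en-1-yn-3-one | CC(C)=CCC(=O)C#C[Si](C)(C)C | intermediate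
14 | (S)-6-methyl-1-(trimethylsilyl)hept-5-en-1-yn-3-ol | CC(C)=CC[C@H](O)C#C[Si](C)(C)C | intermediate
15 | (S)-tert-butyldimethyl{[6-methyl-1-(trimethylsilyl)hept-5-en-1-yn-3-yl]oxy}silane | CC(C)=CC[C@H](O[Si](C)(C)C(C)(C)C)C#C[Si](C)(C)C | intermediate
16 | (S)-tert-butyldimethyl[(6-methylhept-5-en-1-yn-3-yl)oxy]silane | CC(C)=CC[C@H](O[Si](C)(C)C(C)(C)C)C#C | intermediate
17 | chlorobis(triphenylphosphine)(3,6-dimethoxyphthaloyl)cobalt (five-membered diacyl metallacycle) | COc1ccc(OC)c2c1C(=O)[Co-2](Cl)([P+](c3ccccc3)(c3ccccc3)c3ccccc3)([P+](c3ccccc3)(c3ccccc3)c3ccccc3)C2=O | intermediate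
18 | (S)-2-[1-(tert-butyldimethylsilyloxy)-4-methylpent-3-en-1-yl]-5,8-dimethoxy-1,4-naphthoquinone | CC(C)=CC[C@H](O[Si](C)(C)C(C)(C)C)C1=CC(=O)c2c(OC)ccc(OC)c2C1=O | intermediate
19 | (S)-2-(1-hydroxy-4-methylpent-3-en-1-yl)-5,8-dimethoxy-1,4-naphthoquinone | CC(C)=CC[C@H](O)C1=CC(=O)c2c(OC)ccc(OC)c2C1=O | intermediate
20 | (S)-1-(5,8-dimethoxy-1,4-dioxo-1,4-dihydronaphthalen-2-yl)-4-methylpent-3-en-1-yl 2-methylpropanoate | CC(C)=CC[C@H](OC(=O)C(C)C)C1=CC(=O)c2c(OC)ccc(OC)c2C1=O | intermediate
21 | (S)-4-methyl-1-(1,4,5,8-tetraoxo-1,4,5,8-tetrahydronaphthalen-2-yl)pent-3-en-1-yl 2-methylpropanoate | CC(C)=CC[C@H](OC(=O)C(C)C)C1=CC(=O)C2=C(C1=O)C(=O)C=CC2=O | intermediate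
22 | isobutyryl alkannin, (S)-1-(5,8-dihydroxy-1,4-dioxo-1,4-dihydronaphthalen-2-yl)-4-methylpent-3-en-1-yl 2-methylpropanoate | CC(C)=CC[C@H](OC(=O)C(C)C)C1=CC(=O)c2c(O)ccc(O)c2C1=O | target

**Step count**
Total: 12 steps. Longest linear sequence: 9 steps (steps 4–12, from acid 8); the dione branch is 3 steps (steps 1–3).

**Steps most likely to fail**

1. Step 9. Chloride abstraction may not be followed by productive alkyne uptake: silver ion can form an acetylide with the terminal alkyne or trigger its oligomerisation, and the cationic metallacycle can decompose at the temperature a hindered propargylic ether needs for insertion. Fallback, setting out from 7 and returning at 18: metallacycle 17 would be made with ClCo(PPh3)3 as before but isolated by precipitation, then heated with dimethylglyoxime in pyridine so that both phosphines are exchanged for the N,N-chelate and pyridine, giving chloro(dimethylglyoxime)(pyridine)(3,6-dimethoxyphthaloyl)cobalt F1. F1, alkyne 16 and CoCl2·6H2O in 1,2-dichloroethane at 80 °C should then deliver 18. This replaces silver-mediated halide abstraction on the phosphine complex by Lewis acid-assisted ligand dissociation from an isolated, phosphine-free complex, so neither silver ion nor free phosphine is present when the alkyne is introduced.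

2. Step 12. The electron-poor dimethoxy ring may be oxidised incompletely while the trisubstituted alkene is attacked, and during the dithionite work-up over-reduction to the hydroquinone can expel the acyloxy group through a quinone methide. Fallback, setting out from 20 and returning at 22: reductive acetylation (Zn dust, Ac2O, NaOAc) should trap the hydroquinone as it forms to give (S)-1-(1,4-diacetoxy-5,8-dimethoxynaphthalen-2-yl)-4-methylpent-3-en-1-yl 2-methylpropanoate F2. (NH4)2Ce(NO3)6 in aqueous MeCN at 0 °C would then demethylate oxidatively only the more electron-rich dimethoxy ring, giving (S)-1-(1,4-diacetoxy-5,8-dioxo-5,8-dihydronaphthalen-2-yl)-4-methylpent-3-en-1-yl 2-methylpropanoate F3. Brief K2CO3/MeOH at 0 °C should cleave the two aryl acetates much faster than the hindered secondary isobutyrate, and the liberated naphthazarin is 22 through its tautomer equilibrium. No diquinone and no reducing work-up are involved.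

3. Step 6. The skipped alkene may migrate into conjugation at the ruthenium hydride before the carbonyl is reduced, and facial selectivity may erode, which would compromise the only stereocentre of the route. Fallback, setting out from 13 and returning at 14: Midland reduction with (S)-Alpine-Borane (B-isopinocampheyl-9-borabicyclo[3.3.1]nonane from (−)-α-pinene), neat at rt, followed by acetaldehyde and ethanolamine work-up. This is a stoichiometric, metal-free hydride transfer through a boat-like six-membered transition state in which the linear alkynyl group acts as the small substituent and which is expected to give the (S)-carbinol. No compound outside the list is made (F0).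

**Further compounds**
F1 | step 9 | chloro(dimethylglyoxime)(pyridine)(3,6-dimethoxyphthaloyl)cobalt | COc1ccc(OC)c2c1C(=O)[Co-3]3(Cl)([n+]4ccccc4)([N+](O)=C(C)C(C)=[N+]3O)C2=O
F2 | step 12 | (S)-1-(1,4-diacetoxy-5,8-dimethoxynaphthalen-2-yl)-4-methylpent-3-en-1-yl 2-methylpropanoate | CC(C)=CC[C@H](OC(=O)C(C)C)c1cc(OC(C)=O)c2c(OC)ccc(OC)c2c1OC(C)=O
F3 | step 12 | (S)-1-(1,4-diacetoxy-5,8-dioxo-5,8-dihydronaphthalen-2-yl)-4-methylpent-3-en-1-yl 2-methylpropanoate | CC(C)=CC[C@H](OC(=O)C(C)C)c1cc(OC(C)=O)c2C(=O)C=CC(=O)c2c1OC(C)=O
F0 | step 6 | none | none
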